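We start from the solid.

| setting | Thursday's | flask |
|---|---|---|
| Ji | 0.10 M | 0.10 M |
| Rx | 0.20 M | 0.200 M |
| remark | the very flask that is asked about, followed so far |  |
| time |  | 2.5 h |

Thursday's run (percent of the Ji charged)

| time / min | Ul.Jo / % | Xa / % | Qo / % | Ji / % | Ul / % |
|---|---|---|---|---|---|
| 5.00 | 2 | 1 | 9 | 91 | 0 |
| 15.0 | 0 | 0 | 19 | 81 | 0 |
| 25.0 | 0 | 0 | 26 | 71 | 5 |
| 40.0 | 1 | 0 | 34 | 61 | 8 |
| 60.0 | 0 | 0 | 35 | 50 | 15 |
| 80.0 | 2 | 0 | 39 | 47 | 18 |

(readings scatter by 1.5 percentage points)

- amounts and yields of Ul.Jo count Wa too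
- given per volume of solution although it is solid: Wa, Ji
- the earlier runs were read with a standard deviation of 1.5 percentage points
- steps under discussion: Qo <-> Ul; Rx -> Jo; Ul + Jo -> Ul.Jo; Wa <-> Ul.Jo; Ul.Jo -> Xa; Ji <-> Qo
- at the start none of Ji is in solution
- Qo means what is dissolved; the solid is not counted in it

* the species that holds most of what was charged as Ji, at 2.5 h (Ul.Jo / Xa / Ul / Qo)
* the largest share itself, whichever of these holds it, in percent of the Ji charged

Thursday's run is this very flask, so we follow the fraction of Ji left and not what is made. Ji reads 47 % at 80.0 min, so 73.4 min is the time in which the fraction of Ji left halves, the half-time of the solid. But the reading at 40.0 min is 61 % against 68.5 % by this rule, and the reading at 60.0 min is 50 % against 56.7 %, so the rule, fixed on the last reading, is rough. At 2.5 h we reckon 24.3 % of the Ji left, so 75.7 % has gone into solution. Qo read 39 % at the last reading, and if it keeps that level, 36.7 % remains for Ul and what lies beyond it. That is less than the amount in Qo, so we commit to Qo, narrowly.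

The forecast names Qo, at 39 %: “Qo narrowly holds the most, though Ul is close”.

The flask gives Qo at 40.3 %, with Ul at 29.1 %.

    Qo ⇌ Ul (K = 1.60, k = 0.00980 min⁻¹)
    Rx → Jo (k = 0.00430 min⁻¹)
    Ul + Jo → Ul.Jo (k = 0.0410 L mol⁻¹ min⁻¹)
    Wa ⇌ Ul.Jo, rate k4*(cs4 - [Ul.Jo]) while solid is left; crystals form when [Ul.Jo] > cs4 (solubility = 38.0 mM, k = 0.990 min⁻¹)
    Ul.Jo → Xa (k = 0.00850 min⁻¹)
    Ji ⇌ Qo, rate k6*(cs6 - [Qo]) while solid is left; crystals form when [Qo] > cs6 (solubility = 46.0 mM, k = 0.0410 min⁻¹)

Ji in this flask stands at 24.3 % at 2.50 h, where the half-time of the solid gave 24.3 %. Qo leads there because of the time given: the same flask at 25.0 h keeps 1.65 % of Qo against 40.3 %. For the same flask read at 10.0 h, the half-time leaves 0.346 % of the Ji and the flask shows 0 %, and there Qo has fallen to 15.2 % while Xa holds 53.8 %.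

(The earlier runs and the new flask come from a simulation from invented constants, and the scatter is random.)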